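A leftover of substrate goes into a stirred two-phase flask with an equal amount of reagent, and the question is how much target stands at the end of the run. Target here always includes its share in the second phase.

substrate 0.10 M; reagent in the second phase 0.100 M; protic impurity 0.0100 M; time 5.0 min; volume of the second phase over the first 2.0

* how much target and product in the second phase together there is at 5.0 min, in percent of the substrate charged
* the change that raises the amount of target and product in the second phase together at 5.0 min, in percent of the substrate charged most ("none" if none brings more than 2 percentage points) (alder / cedar / maple / none)
* amount of target and product in the second phase together at 5.0 min, in percent of the substrate charged, after alder

- percentages count the substrate that a species holds: one homo dimer counts as two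
- target is meant together with its product in the second phase
- a step written with two of one species runs at k times the square of its concentration and takes two of it each time
- in the second phase: reagent in the second phase, product in the second phase; everything else is in the first
- charges count per volume of the first phase; a concentration in a rate is the amount of a species over the volume of its own phase; every rate counts per litre of the first phase
- run time (flask): 5.0 min

    reagent in the reaction phase ⇌ reagent in the second phase, rate k1*([reagent in the reaction phase] - [reagent in the second phase]/K1) per volume of the first phase (K1 = 0.89, k1 = 0.24 /s)
    substrate + reagent in the reaction phase → target (k2 = 0.091 /M/s)
    target ⇌ product in the second phase, rate k3*([target] - [product in the second phase]/K3) per volume of the first phase (K3 = 0.27, k3 = 0.12 /s)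
    target → decomposed product (k4 = 0.014 /s)
    reagent in the reaction phase + protic impurity → quenched reagent (k5 = 0.12 /M/s)
    2 substrate → homo dimer (k6 = 0.0048 /M/s)
    reagent in the reaction phase → decomposed reagent (k7 = 0.0023 /s)

Two chemists argue over this flask. The first keeps a tally. Reagent evens out between the phases in 2.67 s, which is short against the run, so 36.0% of it works in the reaction phase. Counting turnovers, the making constant times that reagent times the run gives 0.982. With equal charges, substrate and reagent each fall to one over one plus that count, 50.5%, so the tally says 49.5% of the substrate ends as target and stays there.

I hold the second view, a leak. Target decays in the first phase, where 64.9% of it sits, so I use the holding time, one over the decay constant times that share: 1.83 min. The run contains 2.73 holding times, so I estimate target in hand not as the sum of what was made but as the making rate times the holding time, the quasi-steady-state estimate, and I take that as a rough figure. At the charge that level is 36.0% of the substrate. With substrate and reagent each at the tally's fraction, it drops to about a quarter, which gives 9.17%. Target evens out in 2.92 s, far shorter than the holding time, so I expect little from alder or maple. Doubling the reagent raises the making rate, so I choose cedar.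

The forecast stands on my side but comes from its own hand integration: 9.4%, 9.4% after alder, and cedar, since “doubling the reagent directly speeds formation”.

The run gives 9.86%, and 9.85% after alder. The best change is cedar, worth 4.8 percentage points, against −0.0072 points for alder and −0.025 points for maple. The tally's figure stands well above the result.

The tally has its region early: at 0.500 min, short against the holding time, this flask held 6.81% target out of 10.4% substrate gone. At 5.0 min, the making constant times this flask's substrate and reagent readings times the holding time gives 6.30%, which is 0.639 of the amount found, so target in this flask stood above that level. The flask left until 8.0 min has run 4.37 holding times. Its readings give 3.24%, a ratio of 0.611 to the target it held, 5.30%.

All constants were chosen freely; the run is a simulation.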